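## Analysis of the target

The target (39) is an eighteen-carbon chain, numbered here from the ester carbonyl C1 to C18, with methyl branches at C2, C6, C10, C14 and C18. C3 and C6 are bridged by an O–O unit into a 1,2-dioxane, C14 carries a free tertiary hydroperoxide, and the chain ends in the trisubstituted C17=C18 alkene.

There are five stereocentres: C2 (R), C3 (S), C6 (R), C10 (R) and C14 (R). C2 and C3 form a syn methyl/oxygen pair, and on the ring the C3 side chain is cis to the C6 methyl group. C10 and C14 are isolated: C10 lies four bonds from both C6 and C14, so no neighbouring centre can relay its configuration.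

C6 and C14 are fully substituted C–OO centres. A peroxide can be put on such a carbon with defined configuration only by invertive opening of a strained ether, which fixes the oxygenation early in both halves of the molecule.

The sensitive groups are:
- the two O–O bonds, which exclude metal-catalysed hydrogenation, low-valent metals and organolithium or Grignard reagents on peroxide-bearing intermediates;
- the β-peroxy ester, where deprotonation at C2 would open the ring by elimination;
- the free hydroperoxide;
- the C17=C18 alkene, which is at risk from electrophiles and from over-reduction.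

The difficulty is that C10 has to be created in a fragment that already contains a peroxide and the C17=C18 alkene. The strategy rests on reading C8–C10 as a 3-methyl-2-enal: a flavin ene-reductase reduces only the conjugated C9=C10 bond, sets C10 under enzyme control, and leaves O–O bonds and the isolated alkene alone.

## Retrosynthetic reasoning

**39 ⇒ 38.** The last operation only unmasks the C14 hydroperoxide. A free tertiary OOH would not survive ylides, hydrides, amide bases or the sulfur oxidation, so it travels as the mixed peroxyketal of 38. Mild aqueous acid releases it without touching the ring peroxide, the ester or C17=C18.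

**38 ⇒ 37 ⇒ 18 + 36 (C7–C8).** The chain is cut next to the ring. C7 cannot be the nucleophile, because a carbanion there is β to the ring peroxide and would expel it. C7 cannot be an SN2 electrophile either, because C6 is quaternary. As a carbonyl electrophile C7 is ideal: aldehyde 36 has no α-hydrogen. C8 therefore carries the nucleophile as the tetrazolyl sulfone 18; olefination gives 37 and a metal-free hydrogen transfer saturates C7=C8. This cut makes the route convergent and keeps C2/C3/C6 in one fragment and C10/C14 in the other.

**18 ⇒ 15.** Only the oxidation level at C8 changes: aldehyde 15 is reduced to alcohol 16, converted to sulfide 17 and oxidised to 18.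

**15 ⇒ 14 (the C10–H and C9–H bonds).** No skeletal bond is cut. Aldehyde 15 is the dihydro form of the (E)-enal 14, a 7-peroxy-6,7-dihydrofarnesal. The forward reaction must add hydride to one face of C10 without touching the peroxyketal or C17=C18; an ene-reductase does this. Placing the step on the side-chain fragment, before the union, lets the C10 configuration be secured on a small molecule.

**14 ⇒ 12 ⇒ 10 + 11 (C9=C10), and 10 ⇒ 9 ⇒ 8 (C11=C12).** The enal comes from the (E)-enoate 12, made by Horner–Wadsworth–Emmons reaction of methyl ketone 10 with phosphonate 11. Ketone 10 comes from aldehyde 8 through enone 9. Both olefinations use stabilised phosphorus reagents, which are too weakly basic to eliminate the β-peroxy group of 8 and do not attack O–O bonds. Enoate 12 must be a single geometric isomer, because the alkene geometry decides which face of C10 the enzyme reduces.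

**8 ⇒ 7 ⇒ 6 ⇒ 5 ⇒ 3 ⇒ 1 (the C14–OO bond).** The tertiary peroxide is traced to oxetane 5, opened at C14 with inversion by a peroxide nucleophile. The oxetane comes from 1,3-diol 3, and 3 from (R)-linalool (1) by hydroboration of its vinyl group. Linalool supplies C12–C18, the homoprenyl group and the C14 oxygen in the configuration that inversion converts into 14R. The primary alcohol freed in 6 is the handle for chain extension.

**36 ⇒ 35 ⇒ 33 (the O2–C6 bond).** The dioxane is opened to a C3 hydroperoxide and a C6–C7 epoxide. In the forward direction the terminal peroxide oxygen attacks the tertiary epoxide carbon (6-exo, Markovnikov) with inversion, which sets C6 and frees the C7 hydroxymethyl group that becomes the aldehyde of 36. C1 is already the methyl ester in 33, so no oxidation is needed after the peroxide ring exists.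

**33 ⇒ 32 ⇒ 30 ⇒ 26 + 28 (the O1–C3 bond).** The C3 peroxide is installed by SN2 displacement on the activated alcohol 26 with the protected hydroperoxide 28, made from alkene 27. Inversion turns the anti C2/C3 pair of 26 into the syn pair of the target. At this stage C1 is a vinyl group, not an ester, so no β-elimination can compete; the vinyl group becomes the ester in 33 afterwards. The epoxide of 32 is kept masked in 30 as a silyloxy tosylate and released by fluoride.

**26 ⇒ 24 (C2–C3), and 24 ⇒ 22 ⇒ 20 ⇒ 19 (C4–C5).** Reagent-controlled anti-crotylboration of aldehyde 24 sets C2 and C3 together. Aldehyde 24 comes from (S)-2-methylglycidol (19): an allyl nucleophile opens the epoxide at its CH2 group, which places the glycidol oxygen on C6 in the configuration that the later invertive ring closure requires.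

## Alternatives that were turned down

**Alternative 1: the hydroperoxide–epoxide ring closure as the centre of the strategy.**
- Disconnection: the O2–C6 bond, then C7–C8.
- Forward key step: acid frees the C3 hydroperoxide of the silyl-protected peroxyketal epoxide A2; its terminal oxygen opens the 2,2-disubstituted epoxide at C6 with inversion to give dioxane A1, with a C7 hydroxymethyl handle.
- For: the exo and Markovnikov preferences point to the same carbon, the closure is stereospecific, and C3 and C6 come from independently set centres.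
- Against: the strategy solves the part of the molecule for which stereospecific chemistry already exists and is silent on C10. C10 would have to be bought from a chiral-pool C10 unit whose other end is poorly suited to building the C14 tertiary hydroperoxide, or set by auxiliary chemistry before any peroxide is present. In A1, C1 is still a silyl ether; reaching the ester means desilylation and two oxidations through an α-methyl-β-peroxy aldehyde, which can epimerise at C2 or eliminate the peroxide, late in the route.
- Comparison: on the ring closure itself this alternative is as strong as the chosen route, which closes its ring the same way (33 to 35) but with C1 already an ester. The chosen strategy adds a catalyst-controlled answer for C10, set on a small fragment where it can be checked before the union.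

**Alternative 2: enantioselective allylation of a tertiary cyclic peroxycarbenium ion.**
- Disconnection: C6–C7.
- Forward key step: a confined chiral imidodiphosphorimidate acid ionises the C6 methoxy group of bis-peroxyketal A4, and an allylsilane adds to the ion paired with the chiral anion to give A3.
- For: it is by far the shortest entry to the ring, catalytic, and from trivial materials. On step economy for the ring it is stronger than the chosen route.
- Against: the enantio-determining event must distinguish a methyl group from a ring methylene flanking a planar peroxycarbenium ion, a small steric difference, at a tertiary centre where ion-pair control is least developed. Peroxycarbenium ions under strong acid can also lose the O–O bond by rearrangement. A3 is still a C3 anomer mixture; C3 and C2 would need a second peroxycarbenium addition whose 3,6-selectivity depends on the ring telling a methyl from an alkyl group at C6. C10 and C14 are not addressed.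
- Comparison: two unproven selectivity events stand against the chosen route's stereospecific, known steps for the ring and one uncertain step of a known biocatalytic type.

**Alternative 3: dioxolanone alkylation to build the C14 quaternary carbon.**
- Disconnection: C14–C15.
- Forward key step: the lithium enolate of cis-dioxolanone A6 is alkylated by iodide A7 anti to the tert-butyl group to give A5.
- For: self-regeneration of the stereocentre is highly diastereoselective, and A5 could reach a higher enantiomeric purity at C14 than commercial linalool. On this point the alternative is stronger.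
- Against: A5 delivers a tertiary C–O bond, not a C–OO bond. The peroxide can only be introduced by the same invertive oxetane opening, which needs a 1,3-diol. The carbonyl carbon of A5 is only C13, so reduction, one-carbon homologation and protecting-group steps are needed to reach the stage of diol 3, which linalool gives in one step. Alkylating the hindered enolate with the unactivated iodide A7 is also slow and competes with elimination. C10 is again left open.
- Comparison: the chosen strategy gives up a little enantiomeric security at C14 for brevity and spends its effort on C10.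

Key step: step 11

## Route

Remark on the chemistry: the ene-reductase is a catalyst, used as isolated protein (from a commercial ene-reductase panel or by recombinant expression). Low-molecular-weight peroxides (6, 28) are handled in solution and not concentrated to dryness.

**Step 1**
Reactants: 1 (R)-linalool
Product: 3 (3R)-3,7-dimethyloct-6-ene-1,3-diol, via alkylborane 2 (not isolated)
Conditions: 9-BBN, THF, 0 °C → rt; then NaOH (3 M), 30% H2O2, 0 °C → rt
Reagents that add atoms: hydrogen peroxide, OO
Why: Anti-Markovnikov hydroboration with 9-BBN takes place only at the unhindered vinyl group (the trisubstituted C17=C18 alkene reacts far more slowly), and oxidation with retention gives the 1,3-diol; C14 is not touched.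

**Step 2**
Reactants: 3 (3R)-3,7-dimethyloct-6-ene-1,3-diol
Product: 5 (2R)-2-methyl-2-(4-methylpent-3-en-1-yl)oxetane, via monotosylate 4 (not isolated)
Conditions: TsCl, Et3N, DMAP (cat.), CH2Cl2, 0 °C; then KOtBu, THF, 0 °C → rt
Reagents that add atoms: none
Why: The primary hydroxyl is sulfonylated selectively and the tertiary alkoxide closes the four-membered ring by intramolecular Williamson etherification (4-exo-tet); the C14–O bond is not broken, so C14 keeps its configuration.

**Step 3**
Reactants: 5 (2R)-2-methyl-2-(4-methylpent-3-en-1-yl)oxetane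
Product: 6 (3S)-3-hydroperoxy-3,7-dimethyloct-6-en-1-ol
Conditions: H2O2 (anhydrous, in Et2O), TMSOTf (0.2 equiv), Et2O, −78 → −20 °C
Reagents that add atoms: hydrogen peroxide, OO
Why: Acid-activated 2,2-disubstituted oxetanes are opened by hydrogen peroxide at the more substituted carbon with inversion (known perhydrolysis to 3-hydroperoxyalkanols), which converts the linalool C14–O bond into the C14–OO bond of the required configuration. Low temperature and a sub-stoichiometric silyl triflate are chosen to keep the opening invertive, and trapping of C14 by C17=C18 would need a four-membered ring or an anti-Markovnikov closure.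

**Step 4**
Reactants: 6 (3S)-3-hydroperoxy-3,7-dimethyloct-6-en-1-ol
Product: 7 (3S)-3-[(2-methoxypropan-2-yl)peroxy]-3,7-dimethyloct-6-en-1-ol
Conditions: 2-methoxypropene (1.1 equiv), PPTS (cat.), CH2Cl2, −20 → 0 °C
Reagents that add atoms: 2-methoxypropene, C=C(C)OC
Why: Peroxyketal formation: the hydroperoxide is the more acidic and, through the alpha effect, the more nucleophilic hydroxyl and should add first to the protonated enol ether, and any mixed ketal on the primary alcohol is much more labile and is lost in the mildly acidic work-up. The peroxyketal is stable to base, stabilised ylides and cold hydride.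

**Step 5**
Reactants: 7 (3S)-3-[(2-methoxypropan-2-yl)peroxy]-3,7-dimethyloct-6-en-1-ol
Product: 8 (3S)-3-[(2-methoxypropan-2-yl)peroxy]-3,7-dimethyloct-6-enal
Conditions: Dess–Martin periodinane, NaHCO3, CH2Cl2, 0 °C → rt
Reagents that add atoms: none
Why: Buffered Dess–Martin oxidation is neutral, so the β-peroxy aldehyde is not exposed to amine bases that would eliminate the peroxide; the aldehyde is used directly.

**Step 6**
Reactants: 8 (3S)-3-[(2-methoxypropan-2-yl)peroxy]-3,7-dimethyloct-6-enal
Product: 9 (3E,6S)-6-[(2-methoxypropan-2-yl)peroxy]-6,10-dimethylundeca-3,9-dien-2-one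
Conditions: Ph3P=CHC(O)CH3, CH2Cl2, rt
Reagents that add atoms: 1-(triphenylphosphoranylidene)propan-2-one, CC(=O)C=P(c1ccccc1)(c1ccccc1)c1ccccc1
Why: Wittig reaction with a stabilised ylide forms the C11=C12 bond; the ylide is too weakly basic to eliminate the β-peroxy group and does not reduce the peroxyketal.

**Step 7**
Reactants: 9 (3E,6S)-6-[(2-methoxypropan-2-yl)peroxy]-6,10-dimethylundeca-3,9-dien-2-one
Product: 10 (6R)-6-[(2-methoxypropan-2-yl)peroxy]-6,10-dimethylundec-9-en-2-one
Conditions: KO2CN=NCO2K, AcOH (slow addition), CH2Cl2, 0 °C → rt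
Reagents that add atoms: none
Why: Diimide reduction transfers H2 in a concerted syn fashion and leaves O–O bonds intact; the conjugated disubstituted C11=C12 bond is much more reactive than the isolated trisubstituted C17=C18 bond. Azodicarboxylate is used because sulfonyl hydrazides would condense with the ketone.

**Step 8**
Reactants: 10 (6R)-6-[(2-methoxypropan-2-yl)peroxy]-6,10-dimethylundec-9-en-2-one; 11 triethyl phosphonoacetate
Product: 12 ethyl (2E,7R)-7-[(2-methoxypropan-2-yl)peroxy]-3,7,11-trimethyldodeca-2,10-dienoate
Conditions: NaH, THF, 0 °C → rt; (Z) isomer removed on silica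
Reagents that add atoms: none
Why: Horner–Wadsworth–Emmons olefination of the methyl ketone forms C9=C10 with the E isomer favoured; the minor Z ester expected from a methyl ketone is separated here because the enzyme step needs a single geometry.

**Step 9**
Reactants: 12 ethyl (2E,7R)-7-[(2-methoxypropan-2-yl)peroxy]-3,7,11-trimethyldodeca-2,10-dienoate
Product: 13 (2E,7R)-7-[(2-methoxypropan-2-yl)peroxy]-3,7,11-trimethyldodeca-2,10-dien-1-ol
Conditions: i-Bu2AlH (2.2 equiv), CH2Cl2, −78 °C; KNaC4H4O6 (aq)
Reagents that add atoms: none
Why: 1,2-Reduction of the enoate with i-Bu2AlH at −78 °C is fast, while a hindered dialkyl peroxyketal is reduced only slowly at this temperature; the alkene geometry is kept.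

**Step 10**
Reactants: 13 (2E,7R)-7-[(2-methoxypropan-2-yl)peroxy]-3,7,11-trimethyldodeca-2,10-dien-1-ol
Product: 14 (2E,7R)-7-[(2-methoxypropan-2-yl)peroxy]-3,7,11-trimethyldodeca-2,10-dienal
Conditions: MnO2 (activated), CH2Cl2, rt
Reagents that add atoms: none
Why: Allylic oxidation with MnO2 is neutral and does not isomerise the E alkene, giving the geranial-type enal as a single isomer.

**Step 11 (key step)**
Reactants: 14 (2E,7R)-7-[(2-methoxypropan-2-yl)peroxy]-3,7,11-trimethyldodeca-2,10-dienal
Product: 15 (3R,7R)-7-[(2-methoxypropan-2-yl)peroxy]-3,7,11-trimethyldodec-10-enal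
Conditions: ene-reductase of the old-yellow-enzyme family (panel hit giving 10R, purified), NADP+ (cat.), D-glucose, glucose dehydrogenase, potassium phosphate buffer pH 7.0, n-heptane (20% v/v), 25 °C
Reagents that add atoms: none
Why: The enal carbonyl is held by the two hydrogen-bond donors of the old-yellow-enzyme active site, which polarises C9=C10; reduced flavin mononucleotide (regenerated by NADPH, itself recycled by glucose dehydrogenase and D-glucose) delivers hydride to the β-carbon C10 and a tyrosine protonates C9 from the opposite face, a net anti addition of H2. The closest known reactions are the ene-reductase reductions of geranial to citronellal and of farnesal to 2,3-dihydrofarnesal, of which 14 is a 6,7-dihydro-7-peroxy analogue. No ring is closed and no skeletal bond is formed. The one new stereocentre, C10, is controlled by the enzyme, which is chosen to deliver hydride to the face of the (E)-3-methyl-2-enal that gives 10R; the remote C14 centre lies outside the region that recognises the enal and is not expected to interfere. Chemoselectivity follows from the mechanism: only a C=C conjugated to the bound carbonyl is activated, so the isolated C17=C18 alkene is untouched, and neither NADPH nor the flavin reduces a hindered dialkyl peroxyketal at pH 7, where the ketal is also hydrolytically stable. Purified enzyme is used so that no alcohol dehydrogenase reduces the carbonyl before the alkene. The step needs geometric integrity of 14, because the Z isomer would bind with methyl and chain exchanged and give the 10S aldehyde; isomerically pure 14, a water-immiscible reservoir phase and a short reaction time guard against E/Z equilibration in the buffer.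

**Step 12**
Reactants: 15 (3R,7R)-7-[(2-methoxypropan-2-yl)peroxy]-3,7,11-trimethyldodec-10-enal
Product: 16 (3R,7R)-7-[(2-methoxypropan-2-yl)peroxy]-3,7,11-trimethyldodec-10-en-1-ol
Conditions: NaBH4, MeOH, 0 °C
Reagents that add atoms: none
Why: Borohydride reduces the aldehyde and leaves dialkyl peroxides and the alkene alone; C10 is β to the carbonyl and cannot epimerise.

**Step 13**
Reactants: 16 (3R,7R)-7-[(2-methoxypropan-2-yl)peroxy]-3,7,11-trimethyldodec-10-en-1-ol
Product: 17 5-{[(3R,7R)-7-[(2-methoxypropan-2-yl)peroxy]-3,7,11-trimethyldodec-10-en-1-yl]sulfanyl}-1-phenyl-1H-tetrazole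
Conditions: 1-phenyl-1H-tetrazole-5-thiol, PPh3, DIAD, THF, 0 °C → rt (PPh3 and DIAD premixed)
Reagents that add atoms: 1-phenyl-1H-tetrazole-5-thiol, Sc1nnnn1-c1ccccc1
Why: Mitsunobu thioetherification of the primary alcohol; the phosphine is consumed at once as the azodicarboxylate adduct, so the hindered peroxyketal, which is reduced only slowly by phosphines, is not attacked.

**Step 14**
Reactants: 17 5-{[(3R,7R)-7-[(2-methoxypropan-2-yl)peroxy]-3,7,11-trimethyldodec-10-en-1-yl]sulfanyl}-1-phenyl-1H-tetrazole
Product: 18 5-{[(3R,7R)-7-[(2-methoxypropan-2-yl)peroxy]-3,7,11-trimethyldodec-10-en-1-yl]sulfonyl}-1-phenyl-1H-tetrazole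
Conditions: (NH4)6Mo7O24·4H2O (cat.), 30% H2O2, EtOH, 0 °C → rt
Reagents that add atoms: hydrogen peroxide, OO
Why: Molybdate-catalysed oxidation with hydrogen peroxide takes the sulfide to the sulfone; sulfur is far more nucleophilic than the trisubstituted alkene, which this reagent does not epoxidise, and low temperature and short contact protect the peroxyketal from the mildly acidic medium.

**Step 15**
Reactants: 19 (S)-2-methylglycidol
Product: 20 (2R)-2-methylhex-5-ene-1,2-diol
Conditions: allylMgCl (2.5 equiv), CuI (10 mol%), THF, −40 → 0 °C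
Reagents that add atoms: allylmagnesium chloride, C=CC[Mg]Cl
Why: Copper-catalysed Grignard opening of the epoxide at its CH2 group forms C4–C5 and leaves the glycidol oxygen on C6 with retention; the Payne rearrangement of the intermediate alkoxide is degenerate (it regenerates 19 of the same configuration), so it cannot erode C6.

**Step 16**
Reactants: 20 (2R)-2-methylhex-5-ene-1,2-diol
Product: 22 (2R)-2-methyl-2-[(triethylsilyl)oxy]hex-5-en-1-yl 4-methylbenzenesulfonate, via hydroxy tosylate 21 (not isolated)
Conditions: TsCl, Et3N, Bu2SnO (2 mol%), CH2Cl2, 0 °C → rt; then 2,6-lutidine, TESOTf, −78 → 0 °C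
Reagents that add atoms: p-toluenesulfonyl chloride, Cc1ccc(cc1)S(Cl)(=O)=O; triethylsilyl trifluoromethanesulfonate, CC[Si](CC)(CC)OS(=O)(=O)C(F)(F)F
Why: Tin-catalysed sulfonylation is selective for the primary hydroxyl of a 1,2-diol, and silylation of the tertiary hydroxyl then masks the future epoxide as a silyloxy tosylate. The tosylate is neopentyl-like and inert to the nucleophiles used later, and the silyl ether oxygen is a poor neighbouring group.

**Step 17**
Reactants: 22 (2R)-2-methyl-2-[(triethylsilyl)oxy]hex-5-en-1-yl 4-methylbenzenesulfonate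
Product: 24 (2R)-2-methyl-5-oxo-2-[(triethylsilyl)oxy]pentyl 4-methylbenzenesulfonate, via ozonide 23 (not isolated)
Conditions: O3, CH2Cl2, −78 °C; then PPh3, −78 °C → rt
Reagents that add atoms: ozone, [O-][O+]=O
Why: Ozonolysis with reductive work-up cleaves the terminal alkene to the C3 aldehyde; the tertiary silyl ether prevents lactol formation.

**Step 18**
Reactants: 24 (2R)-2-methyl-5-oxo-2-[(triethylsilyl)oxy]pentyl 4-methylbenzenesulfonate
Product: 26 (2R,5R,6S)-5-hydroxy-2,6-dimethyl-2-[(triethylsilyl)oxy]oct-7-en-1-yl 4-methylbenzenesulfonate, via borinate 25 (not isolated)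
Conditions: trans-but-2-ene, KOtBu, n-BuLi, THF, −78 → −45 °C; (−)-Ipc2BOMe [from (+)-α-pinene], −78 °C; BF3·OEt2; then 24, −78 °C; then NaOH (3 M), 30% H2O2, rt
Reagents that add atoms: (E)-crotyldiisopinocampheylborane (made in the flask from trans-but-2-ene, C/C=C/C), C/C=C/CB([C@@H]1C[C@@H]2C[C@@H](C2(C)C)[C@H]1C)[C@@H]1C[C@@H]2C[C@@H](C2(C)C)[C@H]1C
Why: Brown crotylation through a chair six-membered transition state: the E-crotyl geometry gives the anti C2/C3 pair, and the isopinocampheyl groups from (+)-α-pinene direct attack to the si face of the aldehyde. C2 is set as in the target and C3 with the configuration that the next inversion corrects; the remote C6 centre has no influence.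

**Step 19**
Reactants: 27 2,3-dimethylbut-2-ene
Product: 28 2-methoxypropan-2-yl hydroperoxide
Conditions: O3, MeOH/CH2Cl2, −78 °C; kept and used as a solution
Reagents that add atoms: ozone, [O-][O+]=O; methanol, CO
Why: Ozonolysis of the tetrasubstituted alkene gives acetone and its carbonyl oxide, which methanol traps as the α-methoxy hydroperoxide; this is the protected hydroperoxide nucleophile for the next step.

**Step 20**
Reactants: 26 (2R,5R,6S)-5-hydroxy-2,6-dimethyl-2-[(triethylsilyl)oxy]oct-7-en-1-yl 4-methylbenzenesulfonate; 28 2-methoxypropan-2-yl hydroperoxide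
Product: 30 (2R,5S,6S)-5-[(2-methoxypropan-2-yl)peroxy]-2,6-dimethyl-2-[(triethylsilyl)oxy]oct-7-en-1-yl 4-methylbenzenesulfonate, via triflate 29 (not isolated)
Conditions: Tf2O, 2,6-lutidine, CH2Cl2, −78 °C; then 28 premixed with KOtBu and 18-crown-6 in THF, −78 → 0 °C
Reagents that add atoms: none
Why: SN2 displacement of a secondary triflate by a peroxide anion with inversion sets C3 (S) and turns the anti pair into the syn pair of the target. The alpha-effect nucleophile is weakly basic and the reaction is run cold to favour substitution over elimination; C1 is still a vinyl group, so no ester-driven β-elimination is possible.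

**Step 21**
Reactants: 30 (2R,5S,6S)-5-[(2-methoxypropan-2-yl)peroxy]-2,6-dimethyl-2-[(triethylsilyl)oxy]oct-7-en-1-yl 4-methylbenzenesulfonate
Product: 32 (2R)-2-[(3S,4S)-3-[(2-methoxypropan-2-yl)peroxy]-4-methylhex-5-en-1-yl]-2-methyloxirane, via hydroxy tosylate 31 (not isolated)
Conditions: Bu4NF, THF, 0 °C → rt
Reagents that add atoms: none
Why: Fluoride removes the silyl group and the tertiary alkoxide displaces the neighbouring primary tosylate (3-exo-tet), forming the C6–C7 epoxide with retention at C6; the peroxyketal is stable to these basic conditions and no ester is yet present.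

**Step 22**
Reactants: 32 (2R)-2-[(3S,4S)-3-[(2-methoxypropan-2-yl)peroxy]-4-methylhex-5-en-1-yl]-2-methyloxirane
Product: 33 methyl (2R,3S)-3-[(2-methoxypropan-2-yl)peroxy]-2-methyl-5-[(2R)-2-methyloxiran-2-yl]pentanoate
Conditions: O3, NaOH (2.5 M in MeOH), CH2Cl2, −78 °C; cold quench into pH 7 phosphate buffer
Reagents that add atoms: ozone, [O-][O+]=O; methanol, CO
Why: Ozonolysis in methanolic NaOH converts a terminal alkene directly into the methyl ester (the aldehyde hemiacetal and the methoxy hydroperoxide are both carried to the ester in the flask); at −78 °C the new α-stereocentre C2 should neither epimerise nor eliminate the β-peroxy group, and peroxyketal and epoxide are inert to cold methoxide.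

**Step 23**
Reactants: 33 methyl (2R,3S)-3-[(2-methoxypropan-2-yl)peroxy]-2-methyl-5-[(2R)-2-methyloxiran-2-yl]pentanoate
Product: 35 methyl (2R)-2-[(3S,6S)-6-(hydroxymethyl)-6-methyl-1,2-dioxan-3-yl]propanoate, via hydroperoxide 34 (not isolated)
Conditions: PPTS (cat.), MeOH, 0 °C; evaporate; then camphorsulfonic acid (10 mol%), CH2Cl2, 0 °C → rt
Reagents that add atoms: none
Why: Mild methanolysis frees the C3 hydroperoxide, whose terminal oxygen then opens the acid-activated epoxide at the tertiary carbon C6 (6-exo, Markovnikov, known intramolecular epoxide opening by hydroperoxides) with inversion; this closes the 1,2-dioxane and sets C6. A C6 epimer from any ionisation would be a separable diastereomer.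

**Step 24**
Reactants: 35 methyl (2R)-2-[(3S,6S)-6-(hydroxymethyl)-6-methyl-1,2-dioxan-3-yl]propanoate
Product: 36 methyl (2R)-2-[(3S,6S)-6-formyl-6-methyl-1,2-dioxan-3-yl]propanoate
Conditions: Dess–Martin periodinane, NaHCO3, CH2Cl2, 0 °C → rt
Reagents that add atoms: none
Why: Neutral Dess–Martin oxidation gives the non-enolisable α-peroxy aldehyde without base that could open the β-peroxy ester; the aldehyde is used promptly.

**Step 25**
Reactants: 18 5-{[(3R,7R)-7-[(2-methoxypropan-2-yl)peroxy]-3,7,11-trimethyldodec-10-en-1-yl]sulfonyl}-1-phenyl-1H-tetrazole; 36 methyl (2R)-2-[(3S,6S)-6-formyl-6-methyl-1,2-dioxan-3-yl]propanoate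
Product: 37 methyl (2R)-2-[(3S,6S)-6-[(1E,4R,8R)-8-[(2-methoxypropan-2-yl)peroxy]-4,8,12-trimethyltrideca-1,11-dien-1-yl]-6-methyl-1,2-dioxan-3-yl]propanoate
Conditions: KN(SiMe3)2 (1.05 equiv), DME, −78 °C (18, 30 min); then 36, −78 °C → rt
Reagents that add atoms: none
Why: Julia–Kocienski olefination: the pre-formed sulfonyl carbanion adds to the aldehyde, and Smiles rearrangement with loss of SO2 and the tetrazolate gives C7=C8. The aldehyde has no α-hydrogen, no free amide base meets the ester, and no carbanion is ever β to an O–O bond; the alkene geometry is irrelevant because it is reduced next.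

**Step 26**
Reactants: 37 methyl (2R)-2-[(3S,6S)-6-[(1E,4R,8R)-8-[(2-methoxypropan-2-yl)peroxy]-4,8,12-trimethyltrideca-1,11-dien-1-yl]-6-methyl-1,2-dioxan-3-yl]propanoate
Product: 38 methyl (2R)-2-[(3S,6R)-6-[(4S,8R)-8-[(2-methoxypropan-2-yl)peroxy]-4,8,12-trimethyltridec-11-en-1-yl]-6-methyl-1,2-dioxan-3-yl]propanoate
Conditions: KO2CN=NCO2K, AcOH, CH2Cl2, 0 °C → rt, reagent in portions with monitoring
Reagents that add atoms: none
Why: Diimide reduction is the standard way to saturate an alkene next to a peroxide; the 1,2-disubstituted C7=C8 bond is reduced faster than the trisubstituted C17=C18 bond, so the reagent is dosed and the reaction followed. The descriptor at C10 changes to S in 38 only because the CIP ranking changes; the centre is not touched.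

**Step 27**
Reactants: 38 methyl (2R)-2-[(3S,6R)-6-[(4S,8R)-8-[(2-methoxypropan-2-yl)peroxy]-4,8,12-trimethyltridec-11-en-1-yl]-6-methyl-1,2-dioxan-3-yl]propanoate
Product: 39 methyl (2R)-2-[(3S,6R)-6-[(4R,8R)-8-hydroperoxy-4,8,12-trimethyltridec-11-en-1-yl]-6-methyl-1,2-dioxan-3-yl]propanoate
Conditions: AcOH/THF/H2O (4:2:1), rt
Reagents that add atoms: none
Why: Acid hydrolysis of the mixed peroxyketal releases the tertiary hydroperoxide; dilute acetic acid is too weak to trigger rearrangement of the hydroperoxide or to affect the dioxane, the ester or the alkene.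

## Compound list

1 | (R)-linalool, (3R)-3,7-dimethylocta-1,6-dien-3-ol | C=C[C@@](C)(CCC=C(C)C)O | starting material
2 | 9-[(3S)-3-hydroxy-3,7-dimethyloct-6-en-1-yl]-9-borabicyclo[3.3.1]nonane | CC(C)=CCC[C@](C)(CCB1C2CCCC1CCC2)O | intermediate (not isolated)
3 | (3R)-3,7-dimethyloct-6-ene-1,3-diol | OCC[C@@](C)(CCC=C(C)C)O | intermediate
4 | (3R)-3-hydroxy-3,7-dimethyloct-6-en-1-yl 4-methylbenzenesulfonate | Cc1ccc(cc1)S(=O)(=O)OCC[C@@](C)(CCC=C(C)C)O | intermediate (not isolated)
5 | (2R)-2-methyl-2-(4-methylpent-3-en-1-yl)oxetane | O1CC[C@@]1(C)CCC=C(C)C | intermediate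
6 | (3S)-3-hydroperoxy-3,7-dimethyloct-6-en-1-ol | OCC[C@](C)(CCC=C(C)C)OO | intermediate
7 | (3S)-3-[(2-methoxypropan-2-yl)peroxy]-3,7-dimethyloct-6-en-1-ol | OCC[C@](C)(CCC=C(C)C)OOC(C)(C)OC | intermediate
8 | (3S)-3-[(2-methoxypropan-2-yl)peroxy]-3,7-dimethyloct-6-enal | O=CC[C@](C)(CCC=C(C)C)OOC(C)(C)OC | intermediate
9 | (3E,6S)-6-[(2-methoxypropan-2-yl)peroxy]-6,10-dimethylundeca-3,9-dien-2-one | CC(=O)/C=C/C[C@](C)(CCC=C(C)C)OOC(C)(C)OC | intermediate
10 | (6R)-6-[(2-methoxypropan-2-yl)peroxy]-6,10-dimethylundec-9-en-2-one | CC(=O)CCC[C@](C)(CCC=C(C)C)OOC(C)(C)OC | intermediate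
11 | triethyl phosphonoacetate | CCOC(=O)CP(=O)(OCC)OCC | starting material
12 | ethyl (2E,7R)-7-[(2-methoxypropan-2-yl)peroxy]-3,7,11-trimethyldodeca-2,10-dienoate | CCOC(=O)/C=C(C)/CCC[C@](C)(CCC=C(C)C)OOC(C)(C)OC | intermediate
13 | (2E,7R)-7-[(2-methoxypropan-2-yl)peroxy]-3,7,11-trimethyldodeca-2,10-dien-1-ol | OC/C=C(C)/CCC[C@](C)(CCC=C(C)C)OOC(C)(C)OC | intermediate
14 | (2E,7R)-7-[(2-methoxypropan-2-yl)peroxy]-3,7,11-trimethyldodeca-2,10-dienal | O=C/C=C(C)/CCC[C@](C)(CCC=C(C)C)OOC(C)(C)OC | intermediate (key-step precursor)
15 | (3R,7R)-7-[(2-methoxypropan-2-yl)peroxy]-3,7,11-trimethyldodec-10-enal | O=CC[C@H](C)CCC[C@](C)(CCC=C(C)C)OOC(C)(C)OC | intermediate (key-step product)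
16 | (3R,7R)-7-[(2-methoxypropan-2-yl)peroxy]-3,7,11-trimethyldodec-10-en-1-ol | OCC[C@H](C)CCC[C@](C)(CCC=C(C)C)OOC(C)(C)OC | intermediate
17 | 5-{[(3R,7R)-7-[(2-methoxypropan-2-yl)peroxy]-3,7,11-trimethyldodec-10-en-1-yl]sulfanyl}-1-phenyl-1H-tetrazole | c1ccccc1-n1nnnc1SCC[C@H](C)CCC[C@](C)(CCC=C(C)C)OOC(C)(C)OC | intermediate
18 | 5-{[(3R,7R)-7-[(2-methoxypropan-2-yl)peroxy]-3,7,11-trimethyldodec-10-en-1-yl]sulfonyl}-1-phenyl-1H-tetrazole | c1ccccc1-n1nnnc1S(=O)(=O)CC[C@H](C)CCC[C@](C)(CCC=C(C)C)OOC(C)(C)OC | intermediate
19 | (S)-2-methylglycidol, [(2S)-2-methyloxiran-2-yl]methanol | OC[C@@]1(C)CO1 | starting material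
20 | (2R)-2-methylhex-5-ene-1,2-diol | C=CCC[C@](C)(CO)O | intermediate
21 | (2R)-2-hydroxy-2-methylhex-5-en-1-yl 4-methylbenzenesulfonate | C=CCC[C@](C)(COS(=O)(=O)c1ccc(C)cc1)O | intermediate (not isolated)
22 | (2R)-2-methyl-2-[(triethylsilyl)oxy]hex-5-en-1-yl 4-methylbenzenesulfonate | C=CCC[C@](C)(COS(=O)(=O)c1ccc(C)cc1)O[Si](CC)(CC)CC | intermediate
23 | (2R)-2-methyl-4-(1,2,4-trioxolan-3-yl)-2-[(triethylsilyl)oxy]butyl 4-methylbenzenesulfonate (both epimers at the trioxolane carbon) | O1OC(CC[C@](C)(COS(=O)(=O)c2ccc(C)cc2)O[Si](CC)(CC)CC)OC1 | intermediate (not isolated)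
24 | (2R)-2-methyl-5-oxo-2-[(triethylsilyl)oxy]pentyl 4-methylbenzenesulfonate | O=CCC[C@](C)(COS(=O)(=O)c1ccc(C)cc1)O[Si](CC)(CC)CC | intermediate
25 | diisopinocampheylborinate of 26 (O-bound boron) | C=C[C@H](C)[C@H](OB([C@@H]1C[C@@H]2C[C@@H](C2(C)C)[C@H]1C)[C@@H]1C[C@@H]2C[C@@H](C2(C)C)[C@H]1C)CC[C@](C)(COS(=O)(=O)c1ccc(C)cc1)O[Si](CC)(CC)CC | intermediate (not isolated)
26 | (2R,5R,6S)-5-hydroxy-2,6-dimethyl-2-[(triethylsilyl)oxy]oct-7-en-1-yl 4-methylbenzenesulfonate | C=C[C@H](C)[C@H](O)CC[C@](C)(COS(=O)(=O)c1ccc(C)cc1)O[Si](CC)(CC)CC | intermediate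
27 | 2,3-dimethylbut-2-ene | CC(C)=C(C)C | starting material
28 | 2-methoxypropan-2-yl hydroperoxide | COC(C)(C)OO | intermediate (reagent)
29 | (2R,5R,6S)-2,6-dimethyl-2-[(triethylsilyl)oxy]-5-{[(trifluoromethyl)sulfonyl]oxy}oct-7-en-1-yl 4-methylbenzenesulfonate | C=C[C@H](C)[C@H](OS(=O)(=O)C(F)(F)F)CC[C@](C)(COS(=O)(=O)c1ccc(C)cc1)O[Si](CC)(CC)CC | intermediate (not isolated)
30 | (2R,5S,6S)-5-[(2-methoxypropan-2-yl)peroxy]-2,6-dimethyl-2-[(triethylsilyl)oxy]oct-7-en-1-yl 4-methylbenzenesulfonate | C=C[C@H](C)[C@@H](OOC(C)(C)OC)CC[C@](C)(COS(=O)(=O)c1ccc(C)cc1)O[Si](CC)(CC)CC | intermediate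
31 | (2R,5S,6S)-2-hydroxy-5-[(2-methoxypropan-2-yl)peroxy]-2,6-dimethyloct-7-en-1-yl 4-methylbenzenesulfonate (formed as its alkoxide) | C=C[C@H](C)[C@@H](OOC(C)(C)OC)CC[C@](C)(COS(=O)(=O)c1ccc(C)cc1)O | intermediate (not isolated)
32 | (2R)-2-[(3S,4S)-3-[(2-methoxypropan-2-yl)peroxy]-4-methylhex-5-en-1-yl]-2-methyloxirane | C=C[C@H](C)[C@@H](OOC(C)(C)OC)CC[C@]1(C)CO1 | intermediate
33 | methyl (2R,3S)-3-[(2-methoxypropan-2-yl)peroxy]-2-methyl-5-[(2R)-2-methyloxiran-2-yl]pentanoate | COC(=O)[C@H](C)[C@@H](OOC(C)(C)OC)CC[C@]1(C)CO1 | intermediate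
34 | methyl (2R,3S)-3-hydroperoxy-2-methyl-5-[(2R)-2-methyloxiran-2-yl]pentanoate | COC(=O)[C@H](C)[C@@H](OO)CC[C@]1(C)CO1 | intermediate (not isolated)
35 | methyl (2R)-2-[(3S,6S)-6-(hydroxymethyl)-6-methyl-1,2-dioxan-3-yl]propanoate | COC(=O)[C@H](C)[C@@H]1CC[C@@](C)(CO)OO1 | intermediate
36 | methyl (2R)-2-[(3S,6S)-6-formyl-6-methyl-1,2-dioxan-3-yl]propanoate | COC(=O)[C@H](C)[C@@H]1CC[C@@](C)(C=O)OO1 | intermediate
37 | methyl (2R)-2-[(3S,6S)-6-[(1E,4R,8R)-8-[(2-methoxypropan-2-yl)peroxy]-4,8,12-trimethyltrideca-1,11-dien-1-yl]-6-methyl-1,2-dioxan-3-yl]propanoate | COC(=O)[C@H](C)[C@@H]1CC[C@@](C)(/C=C/C[C@H](C)CCC[C@](C)(CCC=C(C)C)OOC(C)(C)OC)OO1 | intermediate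
38 | methyl (2R)-2-[(3S,6R)-6-[(4S,8R)-8-[(2-methoxypropan-2-yl)peroxy]-4,8,12-trimethyltridec-11-en-1-yl]-6-methyl-1,2-dioxan-3-yl]propanoate | COC(=O)[C@H](C)[C@@H]1CC[C@@](C)(CCC[C@H](C)CCC[C@](C)(CCC=C(C)C)OOC(C)(C)OC)OO1 | intermediate
39 | methyl (2R)-2-[(3S,6R)-6-[(4R,8R)-8-hydroperoxy-4,8,12-trimethyltridec-11-en-1-yl]-6-methyl-1,2-dioxan-3-yl]propanoate | COC(=O)[C@H](C)[C@@H]1CC[C@@](C)(CCC[C@H](C)CCC[C@](C)(CCC=C(C)C)OO)OO1 | target

## Step count and least certain steps

Total: 27 steps (14 for the side-chain sulfone 18, 10 for the dioxane aldehyde 36 including the one-step preparation of reagent 28, 3 after the union). Longest linear sequence: 17 steps (steps 1–14 and 25–27, from 1).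

**Step 11 (key step).** The most likely failure is erosion of the C10 configuration. This could come from incomplete facial discrimination by the enzyme on a substrate longer and more lipophilic than citral, or from E/Z equilibration of the enal in the aqueous buffer before reduction, since the two geometric isomers are reduced to opposite configurations. Slow turnover caused by poor solubility is the second risk. Fallback: set out from 14 and replace the enzyme by iminium catalysis. A chiral imidazolidinone salt with a Hantzsch ester as hydride donor in cold chloroform reduces β,β-disubstituted enals enantioselectively and is convergent with respect to E/Z geometry, because the iminium ions interconvert faster than they are reduced. The catalyst enantiomer is chosen to give 10R, the peroxyketal and the isolated alkene are not substrates for a Hantzsch ester, and the route is rejoined at 15.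

**Step 20.** The substitution at C3 is next to a branched carbon. Elimination of the triflate towards the conjugated diene (the C2 hydrogen is allylic), or simply slow substitution, could take the material away from the peroxide. Fallback: set out from 26 and reverse the order in which the two C–O bonds of the ring are made, so that the hindered substitution becomes intramolecular.
- Alcohol 26 is converted with MsCl and Et3N into (2R,5R,6S)-2,6-dimethyl-5-[(methylsulfonyl)oxy]-2-[(triethylsilyl)oxy]oct-7-en-1-yl 4-methylbenzenesulfonate F1.
- Bu4NF closes the epoxide to give (3R,4S)-4-methyl-1-[(2R)-2-methyloxiran-2-yl]hex-5-en-3-yl methanesulfonate F2.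
- Ethereal H2O2 with catalytic H3PMo12O40 opens the epoxide at the tertiary carbon with inversion to give (2S,5R,6S)-2-hydroperoxy-1-hydroxy-2,6-dimethyloct-7-en-5-yl methanesulfonate F3.
- One equivalent of KOtBu with 18-crown-6 at 0 °C lets the peroxide anion displace the C3 mesylate (6-exo-tet, inversion) to give [(3S,6S)-6-[(2S)-but-3-en-2-yl]-3-methyl-1,2-dioxan-3-yl]methanol F4.
- Ozonolysis of F4 in methanolic NaOH at −78 °C converts the vinyl group into the methyl ester, and the route is rejoined at 35.

**Step 25.** The β-alkoxide formed when the sulfonyl carbanion adds to the α-peroxy aldehyde could fragment across C6–C7 with loss of the O–O bond before the Smiles rearrangement, or residual base could open the ring at the β-peroxy ester. Fallback: set out from 16 and use a Wittig reaction, which passes through an oxaphosphetane and not a free alkoxide and is established for α-peroxy aldehydes.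
- Alcohol 16 with I2, PPh3 and imidazole gives (3R,7R)-1-iodo-7-[(2-methoxypropan-2-yl)peroxy]-3,7,11-trimethyldodec-10-ene F5.
- PPh3 in warm acetonitrile gives [(3R,7R)-7-[(2-methoxypropan-2-yl)peroxy]-3,7,11-trimethyldodec-10-en-1-yl](triphenyl)phosphonium iodide F6.
- The ylide, generated with NaN(SiMe3)2 at −78 °C, is combined with 36 to give methyl (2R)-2-[(3S,6S)-6-[(1Z,4R,8R)-8-[(2-methoxypropan-2-yl)peroxy]-4,8,12-trimethyltrideca-1,11-dien-1-yl]-6-methyl-1,2-dioxan-3-yl]propanoate F7.
- Diimide reduction as in step 26 rejoins the route at 38. The cis alkene next to the quaternary C6 is strained and should be reduced more readily than the E isomer.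

**Step 26.** Over-reduction at C17=C18 is the risk. The C7=C8 alkene is flanked by the quaternary C6, and diimide distinguishes a hindered disubstituted alkene from a trisubstituted one only moderately, so driving C7=C8 to completion may cost part of the isopropylidene group. Fallback: set out from 37 and take the competing alkene out of play.
- Pyridinium tribromide (one equivalent, with pyridine, CH2Cl2, −78 °C) adds to the more electron-rich trisubstituted alkene to give methyl (2R)-2-[(3S,6S)-6-[(1E,4R,8R)-11,12-dibromo-8-[(2-methoxypropan-2-yl)peroxy]-4,8,12-trimethyltridec-1-en-1-yl]-6-methyl-1,2-dioxan-3-yl]propanoate F8.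
- Diimide then reduces C7=C8 to completion, giving methyl (2R)-2-[(3S,6R)-6-[(4S,8R)-11,12-dibromo-8-[(2-methoxypropan-2-yl)peroxy]-4,8,12-trimethyltridecyl]-6-methyl-1,2-dioxan-3-yl]propanoate F9.
- NaI in acetone at room temperature removes the two bromine atoms by anti elimination and restores C17=C18. Dialkyl peroxides are inert to iodide under neutral conditions. The route is rejoined at 38.

## Further compounds

F0 | step 11 | none | none
F1 | step 20 | (2R,5R,6S)-2,6-dimethyl-5-[(methylsulfonyl)oxy]-2-[(triethylsilyl)oxy]oct-7-en-1-yl 4-methylbenzenesulfonate | C=C[C@H](C)[C@H](OS(C)(=O)=O)CC[C@](C)(COS(=O)(=O)c1ccc(C)cc1)O[Si](CC)(CC)CC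
F2 | step 20 | (3R,4S)-4-methyl-1-[(2R)-2-methyloxiran-2-yl]hex-5-en-3-yl methanesulfonate | C=C[C@H](C)[C@H](OS(C)(=O)=O)CC[C@]1(C)CO1
F3 | step 20 | (2S,5R,6S)-2-hydroperoxy-1-hydroxy-2,6-dimethyloct-7-en-5-yl methanesulfonate | C=C[C@H](C)[C@H](OS(C)(=O)=O)CC[C@@](C)(CO)OO
F4 | step 20 | [(3S,6S)-6-[(2S)-but-3-en-2-yl]-3-methyl-1,2-dioxan-3-yl]methanol | C=C[C@H](C)[C@@H]1CC[C@@](C)(CO)OO1
F5 | step 25 | (3R,7R)-1-iodo-7-[(2-methoxypropan-2-yl)peroxy]-3,7,11-trimethyldodec-10-ene | ICC[C@H](C)CCC[C@](C)(CCC=C(C)C)OOC(C)(C)OC
F6 | step 25 | [(3R,7R)-7-[(2-methoxypropan-2-yl)peroxy]-3,7,11-trimethyldodec-10-en-1-yl](triphenyl)phosphonium iodide | [I-].C(C[C@H](C)CCC[C@](C)(CCC=C(C)C)OOC(C)(C)OC)[P+](c1ccccc1)(c1ccccc1)c1ccccc1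
F7 | step 25 | methyl (2R)-2-[(3S,6S)-6-[(1Z,4R,8R)-8-[(2-methoxypropan-2-yl)peroxy]-4,8,12-trimethyltrideca-1,11-dien-1-yl]-6-methyl-1,2-dioxan-3-yl]propanoate | COC(=O)[C@H](C)[C@@H]1CC[C@@](C)(/C=C\C[C@H](C)CCC[C@](C)(CCC=C(C)C)OOC(C)(C)OC)OO1
F8 | step 26 | methyl (2R)-2-[(3S,6S)-6-[(1E,4R,8R)-11,12-dibromo-8-[(2-methoxypropan-2-yl)peroxy]-4,8,12-trimethyltridec-1-en-1-yl]-6-methyl-1,2-dioxan-3-yl]propanoate (both C11 epimers) | COC(=O)[C@H](C)[C@@H]1CC[C@@](C)(/C=C/C[C@H](C)CCC[C@](C)(CCC(Br)C(C)(C)Br)OOC(C)(C)OC)OO1
F9 | step 26 | methyl (2R)-2-[(3S,6R)-6-[(4S,8R)-11,12-dibromo-8-[(2-methoxypropan-2-yl)peroxy]-4,8,12-trimethyltridecyl]-6-methyl-1,2-dioxan-3-yl]propanoate (both C11 epimers) | COC(=O)[C@H](C)[C@@H]1CC[C@@](C)(CCC[C@H](C)CCC[C@](C)(CCC(Br)C(C)(C)Br)OOC(C)(C)OC)OO1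
A1 | alternative 1 | [(3S,6S)-6-[(2S)-1-{[tert-butyl(diphenyl)silyl]oxy}propan-2-yl]-3-methyl-1,2-dioxan-3-yl]methanol | CC(C)(C)[Si](c1ccccc1)(c1ccccc1)OC[C@H](C)[C@@H]1CC[C@@](C)(CO)OO1
A2 | alternative 1 | tert-butyl{[(2S,3S)-3-[(2-methoxypropan-2-yl)peroxy]-2-methyl-5-[(2R)-2-methyloxiran-2-yl]pentyl]oxy}diphenylsilane | CC(C)(C)[Si](c1ccccc1)(c1ccccc1)OC[C@H](C)[C@@H](OOC(C)(C)OC)CC[C@]1(C)CO1
A3 | alternative 2 | (6S)-3-methoxy-6-methyl-6-(prop-2-en-1-yl)-1,2-dioxane (C3 anomers) | COC1CC[C@@](C)(CC=C)OO1
A4 | alternative 2 | 3,6-dimethoxy-3-methyl-1,2-dioxane | COC1CCC(C)(OC)OO1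
A5 | alternative 3 | (2S,5R)-2-tert-butyl-5-methyl-5-(4-methylpent-3-en-1-yl)-1,3-dioxolan-4-one | CC(C)(C)[C@@H]1OC(=O)[C@@](C)(CCC=C(C)C)O1
A6 | alternative 3 | (2S,5S)-2-tert-butyl-5-methyl-1,3-dioxolan-4-one | CC(C)(C)[C@@H]1OC(=O)[C@H](C)O1
A7 | alternative 3 | 5-iodo-2-methylpent-2-ene | CC(C)=CCCI
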